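The time of reading, 2.0 h, came first in my thinking: I had to know what would be over by then in Sunday's and Thursday's flasks, and the earlier alpha run was my clock.

| flask | free monomer | initiator | remark | time |
|---|---|---|---|---|
| alpha | 0.020 M | 0.087 mM | run made earlier |  |
| Sunday's | 0.020 M | 0.13 mM |  | 2.0 h |
| Thursday's | 0.030 M | 0.13 mM |  | 2.0 h |

alpha run (percent of the free monomer charged)

| time / min | monomer in chains / % |
|---|---|
| 6.00 | 16 |
| 10.0 | 22 |
| 20.0 | 31 |
| 40.0 | 37 |
| 80.0 | 36 |

(scatter of a reading: 2 percentage points)

- which of the two ends with the longer chains by the average number of monomer units in a chain (chains begun, living or dead) ("neither" if they lie within 10%) (Sunday's / Thursday's / neither)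
- average number of monomer units in a chain (chains begun, living or dead) at the end, Sunday's
- average number of monomer units in a chain (chains begun, living or dead) at the end, Thursday's

- the average divides the monomer in chains by the number of chains begun, living and dead together
- the earlier runs were read with a standard deviation of 2 percentage points
- the earlier runs do not show the number of chains; that part of a forecast is a guess
- no earlier run changes the charge of initiator; that part of a forecast is a guess

On the fastest rung stood the rise: alpha levelled near 36.5% of its charge, and its reading at 10.0 min put the approach to that level at 0.0923 min⁻¹, a lifetime τ of 10.8 min, so that 2.0 h was 11.1 lifetimes, if the new flasks kept a similar pace. On the next rung stood the flat stretch: between 40.0 min and 80.0 min the readings moved by 1 percentage point, inside the scatter of 2 points, so anything slower lay out of sight. Alpha could not separate a ceiling from dying chains, but I committed to a ceiling, the equilibrium monomer concentration, and called the free monomer standing under it M_e, 0.0127 M. On that view chains hold the excess of the charge over M_e, and I guessed that M_e held at the new initiator charge and that each initiator began one chain. Sunday's excess of 0.00730 M gave me 56.2 units, and Thursday's 0.0173 M gave 133.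

The forecast also chose Thursday's, but with 64 units (48 to 95) for Sunday's, above mine, and 124 (95 to 175) for Thursday's, below mine: “I take values between the two models, with wide ranges.”

The simulation gave Thursday's the longer chains, with 56.6 units for Sunday's and 133 for Thursday's.

    free monomer + initiator → living end + monomer in chains (k = 18.0 M⁻¹ min⁻¹)
    free monomer + living end → monomer in chains + living end, rate k2*[living end]*[free monomer] (k = 1400 M⁻¹ min⁻¹)
    monomer in chains + living end → free monomer + living end, rate k3*[living end] as long as [monomer in chains] is above zero (k = 17.0 min⁻¹)
    free monomer → decomposition product (k = 3.50 × 10⁻⁴ min⁻¹)

I then put M_e to a neighbour of Thursday's flask, charged with 0.018 M of free monomer and the same initiator. Its charge was 60.0% of Thursday's, but its excess, 0.00530 M, was 30.6% of Thursday's, so I reckoned 40.8 units. The neighbour flask gave 41.2 units, with 67.3% of its charge still free and 29.8% in chains.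

All runs stem from a simulated flask with constants of no real substance, and the scatter is random.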